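**Retrosynthetic overview**
1. 11 ⇒ 10: the C3–Br bond is made last, by electrophilic bromination of the free pyrrole C3 position.
2. 10 ⇒ 7: the C2 ester is a traceless handle, removed by saponification and copper protodecarboxylation.
3. 7 ⇒ 4: cut N1–C7a (vinyl nitrene C–H amination). With this bond cut, ring atoms C3a, C4, C5, C6, C7 and C7a form a 3,5-dibromo-4-methoxyphenyl ring whose mirror plane runs through C3a and C6. C4–H and C7a–H are therefore equivalent, and Br, OMe and Br already sit at C5, C6 and C7.
4. 4 ⇒ 1 + 2: the C2=C3 bond comes from Knoevenagel condensation of the symmetric aldehyde with methyl azidoacetate.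
5. Ring order: the benzene ring is bought; the pyrrole ring is the only ring made (step 2).

Key step: step 2

Remark: the target is a planar, achiral indole with no stereogenic element, so "single enantiomer" means simply the one structure drawn; the only stereochemical feature on the way is the Z geometry of the azidoacrylate 4, which disappears on cyclisation.

**Step 1**
Reactants: 1 3,5-dibromo-4-methoxybenzaldehyde; 2 methyl azidoacetate
Product: 4 methyl (Z)-2-azido-3-(3,5-dibromo-4-methoxyphenyl)acrylate, via azido aldol adduct 3 (not isolated)
Conditions: NaOMe (4 equiv), 2 (4 equiv), MeOH–THF, −15 → 0 °C; then ice-water, filter (azides kept cold and handled in solution)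
Reagents that add atoms: none
Why: Knoevenagel-type aldol–E1cB condensation, in which the azidoacetate enolate adds to the non-enolisable, bromine-activated aldehyde to give 3 and hydroxide is expelled at low temperature before the azide can decompose, the thermodynamically preferred Z-alkene (aryl cis to N3, trans to the ester) being the usual outcome.

**Step 2**
Reactants: 4 methyl (Z)-2-azido-3-(3,5-dibromo-4-methoxyphenyl)acrylate
Product: 7 methyl 5,7-dibromo-6-methoxy-1H-indole-2-carboxylate, via 2H-azirine 5 (not isolated), via 7aH-indole 6 (not isolated)
Conditions: xylenes, reflux (ca. 140 °C), ca. 0.05 M, slow addition of 4 to the boiling solvent, 2–3 h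
Reagents that add atoms: none
Why: Heat expels N2 from the vinyl azide to give a singlet vinyl nitrene that is reversibly stored as the 2H-azirine 5; the nitrene nitrogen then bonds to an ortho carbon of the aryl ring (N1–C7a) in a five-membered closure, best described as a 6π 1,5-electrocyclisation of the N–C2=C3–C3a=C7a array, to give the 7aH-indole 6. A suprafacial 1,5-hydrogen shift from C7a to N1 re-aromatises 6 to the 1H-indole 7. This is the Hemetsberger–Knittel indole synthesis, a reaction type long used on halogenated α-azidocinnamates. The step creates no lasting stereocentre, because the sp3 carbon C7a of 6 is flattened in the hydrogen shift. The selectivity that matters is which ortho carbon is aminated, and the substrate removes the question: the 3,5-dibromo-4-methoxyphenyl ring is symmetric about its C1···C4 axis, so either ortho C–H gives the same indole with bromine at C5 and C7 and methoxy at C6, while the Z geometry of 4 holds the nitrogen next to the ring. Neutral, reagent-free conditions should leave both C–Br bonds, the ether and the ester untouched, and dilution with slow addition should keep the nitrene from reacting with a second molecule.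

**Step 3**
Reactants: 7 methyl 5,7-dibromo-6-methoxy-1H-indole-2-carboxylate
Product: 9 5,7-dibromo-6-methoxy-1H-indole-2-carboxylic acid, via sodium carboxylate 8 (not isolated)
Conditions: 2 M aq NaOH, THF–MeOH, 55 °C; then 1 M HCl to pH 2, 0 °C, filter
Reagents that add atoms: sodium hydroxide, [Na+].[OH-]
Why: Ester saponification (BAc2) followed by acidification, under which the aryl bromides, the aryl methyl ether and the indole ring are inert.

**Step 4**
Reactants: 9 5,7-dibromo-6-methoxy-1H-indole-2-carboxylic acid
Product: 10 5,7-dibromo-6-methoxy-1H-indole
Conditions: Cu powder (0.2 equiv), quinoline, 200 °C, Ar, short heating; acid wash to remove quinoline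
Reagents that add atoms: none
Why: Copper-mediated protodecarboxylation of a heteroaryl carboxylic acid, in which the copper(I) carboxylate loses CO2 to a 2-indolylcopper species that is protonated, the classical way to remove the C2 carboxyl of Hemetsberger indoles, with catalytic copper, inert gas and short heating chosen to spare the two C–Br bonds.

**Step 5**
Reactants: 10 5,7-dibromo-6-methoxy-1H-indole
Product: 11 3,5,7-tribromo-6-methoxy-1H-indole
Conditions: NBS (1.0 equiv), DMF, 0 °C, dark; cold aq Na2S2O3/NaHCO3 work-up
Reagents that add atoms: N-bromosuccinimide, O=C1CCC(=O)N1Br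
Why: Electrophilic aromatic substitution at C3, the enamine-like and most nucleophilic carbon of the N–H indole, while the only free benzenoid position (C4) is flanked by bromine and meta to the methoxy group and one equivalent of NBS at 0 °C limits a second bromination at C2.

**Compound list**
1 | 3,5-dibromo-4-methoxybenzaldehyde | COc1c(Br)cc(C=O)cc1Br | starting material
2 | methyl azidoacetate | COC(=O)CN=[N+]=[N-] | starting material
3 | methyl 2-azido-3-(3,5-dibromo-4-methoxyphenyl)-3-hydroxypropanoate (racemic; both diastereomers) | COC(=O)C(N=[N+]=[N-])C(O)c1cc(Br)c(OC)c(Br)c1 | intermediate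
4 | methyl (Z)-2-azido-3-(3,5-dibromo-4-methoxyphenyl)acrylate | COC(=O)/C(N=[N+]=[N-])=C/c1cc(Br)c(OC)c(Br)c1 | intermediate
5 | methyl 2-(3,5-dibromo-4-methoxyphenyl)-2H-azirine-3-carboxylate (racemic) | COC(=O)C1=NC1c1cc(Br)c(OC)c(Br)c1 | intermediate
6 | methyl 5,7-dibromo-6-methoxy-7aH-indole-2-carboxylate (racemic) | COC(=O)C1=NC2C(Br)=C(OC)C(Br)=CC2=C1 | intermediate
7 | methyl 5,7-dibromo-6-methoxy-1H-indole-2-carboxylate | COC(=O)c1cc2cc(Br)c(OC)c(Br)c2[nH]1 | intermediate
8 | sodium 5,7-dibromo-6-methoxy-1H-indole-2-carboxylate | [Na+].[O-]C(=O)c1cc2cc(Br)c(OC)c(Br)c2[nH]1 | intermediate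
9 | 5,7-dibromo-6-methoxy-1H-indole-2-carboxylic acid | OC(=O)c1cc2cc(Br)c(OC)c(Br)c2[nH]1 | intermediate
10 | 5,7-dibromo-6-methoxy-1H-indole | COc1c(Br)cc2cc[nH]c2c1Br | intermediate
11 | 3,5,7-tribromo-6-methoxy-1H-indole | COc1c(Br)cc2c(Br)c[nH]c2c1Br | target

**Total step count:** 5
**Longest linear sequence:** 5 steps (1 → 4 → 7 → 9 → 10 → 11)

**Steps most likely to fail**

Step 4 (decarboxylation). At about 200 °C copper may insert into the C5–Br and C7–Br bonds, which would lead to hydrodebromination or Ullmann-type N-arylation, and prolonged heating in quinoline may tar the product. The fallback removes the C2 carbon as CO instead of CO2; it sets out from ester 7 and comes back to the route at indole 10. DIBAL-H (THF, −78 → 0 °C) should reduce 7 to (5,7-dibromo-6-methoxy-1H-indol-2-yl)methanol F1. MnO2 (CH2Cl2, rt) should oxidise this to 5,7-dibromo-6-methoxy-1H-indole-2-carbaldehyde F2. Tsuji–Wilkinson decarbonylation with stoichiometric RhCl(PPh3)3 in refluxing toluene should then give 10 without copper and at about 110 °C.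

Step 5 (C3 bromination). Once C3 is filled, a second bromination at C2 may set in, and the unprotected 3-bromoindole may decompose under traces of acid or air during work-up and purification. The fallback goes through an N-acyl indole; it sets out from 10 and comes back at the target 11. Boc2O with catalytic DMAP (MeCN, rt) should give tert-butyl 5,7-dibromo-6-methoxy-1H-indole-1-carboxylate F3. NBS in DMF (rt → 40 °C) should brominate the less nucleophilic N-acyl indole once, at C3, to give tert-butyl 3,5,7-tribromo-6-methoxy-1H-indole-1-carboxylate F4, which is purified at this stage as a stable carbamate. K2CO3 in MeOH at rt should then remove the Boc group and release 11, to be isolated by precipitation with water.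

Step 2 (key step). The nitrene and azirine may be consumed by bimolecular pathways (dimers, tar) faster than the ring closes onto an ortho carbon that is flanked by bromine. The fallback keeps the N1–C7a disconnection but replaces uncatalysed thermolysis by catalytic nitrene transfer; it sets out from 4 and comes back at 7. With Rh2(O2CC3F7)4 (3–5 mol%) in toluene at 40–60 °C, nitrogen should be lost on the metal and a rhodium-bound nitrenoid should carry out the C–H amination, so no free nitrene builds up; no new compound arises (F0).

**Further compounds**
F1 | step 4 | (5,7-dibromo-6-methoxy-1H-indol-2-yl)methanol | OCc1cc2cc(Br)c(OC)c(Br)c2[nH]1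
F2 | step 4 | 5,7-dibromo-6-methoxy-1H-indole-2-carbaldehyde | O=Cc1cc2cc(Br)c(OC)c(Br)c2[nH]1
F3 | step 5 | tert-butyl 5,7-dibromo-6-methoxy-1H-indole-1-carboxylate | COc1c(Br)cc2ccn(C(=O)OC(C)(C)C)c2c1Br
F4 | step 5 | tert-butyl 3,5,7-tribromo-6-methoxy-1H-indole-1-carboxylate | COc1c(Br)cc2c(Br)cn(C(=O)OC(C)(C)C)c2c1Br
F0 | step 2 | none | none
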